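Ring A is disconnected at the C4a–C5 bond and traced to a squarate-derived cyclobutenone attached to C6 of a 2-aryl-3-methoxypyran-4-one, which already holds O1, C2, C3, C4, C4a and C8a. The feature exploited is the ring A sequence C5–OH, C6–H, C7–O, C8–OMe, with the C5 hydroxyl para to the C8 methoxyl. On heating, the racemic 3-benzyloxy-4-methoxycyclobutenone precursor opens to a dienylketene whose ketene carbon closes onto pyranone C5 (the future C4a); enolisation then delivers ring A with its full oxygenation pattern in one operation. Hydrogenolysis of three benzyl ethers ends the synthesis.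

Key step: step 10

Remark: 2,4-bis(benzyloxy)benzaldehyde and 3-hydroxy-4H-pyran-4-one (pyromeconic acid) are taken as purchasable catalogue compounds; the target is achiral, so no stereocentre has to be controlled.

Step 1
Reactants: 1 2,4-bis(benzyloxy)benzaldehyde
Product: 3 2,4-bis(benzyloxy)phenol, via aryl formate 2 (not isolated)
Conditions: mCPBA, CH2Cl2, 0 → 25 °C; aq. NaHCO3 wash; then K2CO3 (0.2 equiv), MeOH, 25 °C
Reagents that add atoms: 3-chloroperoxybenzoic acid (mCPBA), OOC(=O)c1cccc(Cl)c1
Why: Baeyer–Villiger oxidation of the Dakin type, in which the electron-rich dialkoxyaryl group migrates to oxygen in the Criegee intermediate and mild methanolysis of the formate frees the phenol without touching the benzyl ethers.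

Step 2
Reactants: 3 2,4-bis(benzyloxy)phenol
Product: 4 2,4-bis(benzyloxy)-1-methoxybenzene
Conditions: MeI, K2CO3, acetone, reflux
Reagents that add atoms: iodomethane, CI
Why: Williamson ether synthesis on the only acidic hydroxyl present, which fixes the future C5' methoxyl.

Step 3
Reactants: 4 2,4-bis(benzyloxy)-1-methoxybenzene
Product: 5 1,5-bis(benzyloxy)-2-iodo-4-methoxybenzene
Conditions: NIS (1.05 equiv), TFA (cat.), MeCN, 25 °C
Reagents that add atoms: N-iodosuccinimide, O=C1CCC(=O)N1I
Why: Electrophilic aromatic iodination at the open carbon para to one benzyloxy group and ortho to the other, the most activated unhindered site (the carbon between the two benzyloxy groups is flanked on both sides), as in the halogenation of 1,2,4-trialkoxybenzenes.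

Step 4
Reactants: 6 3-hydroxy-4H-pyran-4-one (pyromeconic acid)
Product: 7 3-methoxy-4H-pyran-4-one
Conditions: MeI, K2CO3, acetone, reflux
Reagents that add atoms: iodomethane, CI
Why: Williamson O-methylation of the acidic enolic hydroxyl, which installs the C3 methoxyl of the flavone at the outset.

Step 5
Reactants: 7 3-methoxy-4H-pyran-4-one; 5 1,5-bis(benzyloxy)-2-iodo-4-methoxybenzene
Product: 9 2-[2,4-bis(benzyloxy)-5-methoxyphenyl]-3-methoxy-4H-pyran-4-one, via pyranonylzinc chloride 8 (not isolated)
Conditions: TMPZnCl·LiCl (1.2 equiv), THF, 25 °C; then 5, Pd(OAc)2 (2 mol%), SPhos (4 mol%), THF, 50 °C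
Reagents that add atoms: none
Why: Directed zincation followed by Negishi cross-coupling, in which C2–H, lying between the ring oxygen and the methoxy-bearing carbon, should be the most acidic proton (as C2–H of chromones is toward the same zinc amide), the C–Zn bond tolerates the pyranone carbonyl, and the catalyst formed from Pd(OAc)2 and SPhos couples hindered, electron-rich aryl iodides.

Step 6
Reactants: 10 squaric acid
Product: 11 dibenzyl squarate [3,4-bis(benzyloxy)cyclobut-3-ene-1,2-dione]
Conditions: BnOH (excess), PhMe, reflux, Dean–Stark trap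
Reagents that add atoms: benzyl alcohol, OCc1ccccc1
Why: Azeotropic esterification of the vinylogous diacid, which is acidic enough to catalyse its own esterification and is driven to the diester by removal of water, as for the dibutyl and diisopropyl esters.

Step 7
Reactants: 11 dibenzyl squarate
Product: 13 3-(benzyloxy)cyclobut-3-ene-1,2-dione, via hydroxycyclobutenone 12 (not isolated)
Conditions: LiAlH(OtBu)3 (1.05 equiv), THF, −78 → −20 °C; aq. work-up; then conc. HCl (cat.), CH2Cl2, 25 °C
Reagents that add atoms: water, O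
Why: Chemoselective 1,2-reduction of one squarate carbonyl by the hindered hydride followed by acid-catalysed allylic transposition, in which the carbinol ionises to a benzyloxy-stabilised cyclobutenyl cation, water adds at the benzyloxy-bearing terminus to supply the new carbonyl oxygen and benzyl alcohol is lost, the established semisquarate synthesis known for the isopropyl analogue.

Step 8
Reactants: 9 2-[2,4-bis(benzyloxy)-5-methoxyphenyl]-3-methoxy-4H-pyran-4-one; 13 3-(benzyloxy)cyclobut-3-ene-1,2-dione
Product: 15 6-[2-(benzyloxy)-1-hydroxy-4-oxocyclobut-2-en-1-yl]-2-[2,4-bis(benzyloxy)-5-methoxyphenyl]-3-methoxy-4H-pyran-4-one (racemic), via pyranonylmagnesium chloride 14 (not isolated)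
Conditions: TMPMgCl·LiCl (1.15 equiv), THF, −40 °C; then cannulation into 13 (1.2 equiv), THF, −78 °C; pH 7 buffer
Reagents that add atoms: none
Why: Directed magnesiation at C6–H, the one remaining proton next to the ring oxygen, followed by Grignard-type 1,2-addition to the ketone-like carbonyl of 13, which is more electrophilic than the vinylogous ester carbonyl; the carbinol stereocentre forms as a racemate and is erased in step 10.

Step 9
Reactants: 15 6-[2-(benzyloxy)-1-hydroxy-4-oxocyclobut-2-en-1-yl]-2-[2,4-bis(benzyloxy)-5-methoxyphenyl]-3-methoxy-4H-pyran-4-one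
Product: 16 6-[2-(benzyloxy)-1-methoxy-4-oxocyclobut-2-en-1-yl]-2-[2,4-bis(benzyloxy)-5-methoxyphenyl]-3-methoxy-4H-pyran-4-one (racemic)
Conditions: MeI (10 equiv), Ag2O (3 equiv), 4 Å MS, MeCN, 25 °C, dark
Reagents that add atoms: iodomethane, CI
Why: Purdie methylation of the tertiary carbinol under essentially neutral conditions, a standard etherification of 4-hydroxycyclobutenones that avoids base-induced ring cleavage and puts the future C8 methyl in place; the stereocentre is untouched and stays racemic.

Step 10
Reactants: 16 6-[2-(benzyloxy)-1-methoxy-4-oxocyclobut-2-en-1-yl]-2-[2,4-bis(benzyloxy)-5-methoxyphenyl]-3-methoxy-4H-pyran-4-one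
Product: 19 7-(benzyloxy)-2-[2,4-bis(benzyloxy)-5-methoxyphenyl]-5-hydroxy-3,8-dimethoxy-4H-chromen-4-one, via dienylketene 17 (not isolated), via cyclohexadienone tautomer 18 (not isolated)
Conditions: PhMe (0.01 M, degassed), 110 °C, argon
Reagents that add atoms: none
Why: Thermal conrotatory four-electron ring opening cleaves the bond between the carbonyl carbon and the carbinol carbon of 16 and gives dienylketene 17; the methoxy donor turns outward, so the pyranone ends up cis to the ketene. The ketene carbon then bonds to pyranone C5 in a thermally allowed disrotatory six-electron electrocyclisation, which forms C4a–C5 and closes the six-membered carbocyclic ring A as dienone 18. Enolisation of the doubly activated C4a–H aromatises ring A and leaves the C5 hydroxyl hydrogen-bonded to the C4 carbonyl. The closest known reaction type is the thermal ring expansion of 4-aryl- and 4-alkenyl-4-alkoxycyclobutenones to 4-alkoxyphenols (Moore rearrangement). No stereocentre is created, since the racemic carbinol carbon of 16 and the transient C4a centre of 18 both become planar. The selectivities needed are outward rotation of the methoxy group, secured by its donor character, and the placement of H, OBn and OMe at C6, C7 and C8, which is fixed beforehand by the regiochemistry of step 8, while C5 is the only pyranone carbon within reach of the ketene.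

Step 11
Reactants: 19 7-(benzyloxy)-2-[2,4-bis(benzyloxy)-5-methoxyphenyl]-5-hydroxy-3,8-dimethoxy-4H-chromen-4-one
Product: 20 5,7-dihydroxy-2-(2,4-dihydroxy-5-methoxyphenyl)-3,8-dimethoxy-4H-chromen-4-one (5,7,2',4'-tetrahydroxy-3,8,5'-trimethoxyflavone)
Conditions: H2 (1 atm), Pd/C (10 wt% Pd), EtOAc/MeOH, 25 °C
Reagents that add atoms: none
Why: Catalytic hydrogenolysis of the three aryl benzyl ethers, under which the tetrasubstituted C2=C3 bond of the 3-methoxyflavone, the chelated carbonyl and the methyl ethers should be inert.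

Compound list
1 | 2,4-bis(benzyloxy)benzaldehyde | O=Cc1ccc(OCc2ccccc2)cc1OCc1ccccc1 | starting material
2 | 2,4-bis(benzyloxy)phenyl formate (not isolated) | O=COc1ccc(OCc2ccccc2)cc1OCc1ccccc1 | intermediate
3 | 2,4-bis(benzyloxy)phenol | Oc1ccc(OCc2ccccc2)cc1OCc1ccccc1 | intermediate
4 | 2,4-bis(benzyloxy)-1-methoxybenzene | COc1ccc(OCc2ccccc2)cc1OCc1ccccc1 | intermediate
5 | 1,5-bis(benzyloxy)-2-iodo-4-methoxybenzene | COc1cc(I)c(OCc2ccccc2)cc1OCc1ccccc1 | intermediate
6 | 3-hydroxy-4H-pyran-4-one (pyromeconic acid) | O=c1ccocc1O | starting material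
7 | 3-methoxy-4H-pyran-4-one | COc1coccc1=O | intermediate
8 | chloro(3-methoxy-4-oxo-4H-pyran-2-yl)zinc, LiCl complex (not isolated) | COc1c([Zn]Cl)occc1=O | intermediate
9 | 2-[2,4-bis(benzyloxy)-5-methoxyphenyl]-3-methoxy-4H-pyran-4-one | COc1cc(-c2occc(=O)c2OC)c(OCc2ccccc2)cc1OCc1ccccc1 | intermediate
10 | squaric acid (3,4-dihydroxycyclobut-3-ene-1,2-dione) | OC1=C(O)C(=O)C1=O | starting material
11 | dibenzyl squarate, 3,4-bis(benzyloxy)cyclobut-3-ene-1,2-dione | O=C1C(=O)C(OCc2ccccc2)=C1OCc1ccccc1 | intermediate
12 | 2,3-bis(benzyloxy)-4-hydroxycyclobut-2-en-1-one, racemic (not isolated) | O=C1C(OCc2ccccc2)=C(OCc2ccccc2)C1O | intermediate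
13 | 3-(benzyloxy)cyclobut-3-ene-1,2-dione | O=C1C=C(OCc2ccccc2)C1=O | intermediate
14 | chloro{6-[2,4-bis(benzyloxy)-5-methoxyphenyl]-5-methoxy-4-oxo-4H-pyran-2-yl}magnesium, LiCl complex (not isolated) | COc1c(-c2cc(OC)c(OCc3ccccc3)cc2OCc2ccccc2)oc([Mg]Cl)cc1=O | intermediate
15 | 6-[2-(benzyloxy)-1-hydroxy-4-oxocyclobut-2-en-1-yl]-2-[2,4-bis(benzyloxy)-5-methoxyphenyl]-3-methoxy-4H-pyran-4-one, racemic | OC1(C(OCc2ccccc2)=CC1=O)c1cc(=O)c(OC)c(-c2cc(OC)c(OCc3ccccc3)cc2OCc2ccccc2)o1 | intermediate
16 | 6-[2-(benzyloxy)-1-methoxy-4-oxocyclobut-2-en-1-yl]-2-[2,4-bis(benzyloxy)-5-methoxyphenyl]-3-methoxy-4H-pyran-4-one, racemic | COC1(C(OCc2ccccc2)=CC1=O)c1cc(=O)c(OC)c(-c2cc(OC)c(OCc3ccccc3)cc2OCc2ccccc2)o1 | intermediate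
17 | 6-[(1Z)-2-(benzyloxy)-1-methoxy-4-oxobuta-1,3-dien-1-yl]-2-[2,4-bis(benzyloxy)-5-methoxyphenyl]-3-methoxy-4H-pyran-4-one, pyranonyl cis to the ketene carbon (not isolated) | O=C=C/C(OCc1ccccc1)=C(/OC)c1cc(=O)c(OC)c(-c2cc(OC)c(OCc3ccccc3)cc2OCc2ccccc2)o1 | intermediate
18 | 7-(benzyloxy)-2-[2,4-bis(benzyloxy)-5-methoxyphenyl]-3,8-dimethoxy-4aH-chromene-4,5-dione, racemic at C4a (not isolated) | O=C1C=C(OCc2ccccc2)C(OC)=C2OC(c3cc(OC)c(OCc4ccccc4)cc3OCc3ccccc3)=C(OC)C(=O)C12 | intermediate
19 | 7-(benzyloxy)-2-[2,4-bis(benzyloxy)-5-methoxyphenyl]-5-hydroxy-3,8-dimethoxy-4H-chromen-4-one | COc1cc(-c2oc3c(OC)c(OCc4ccccc4)cc(O)c3c(=O)c2OC)c(OCc2ccccc2)cc1OCc1ccccc1 | intermediate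
20 | 5,7,2',4'-tetrahydroxy-3,8,5'-trimethoxyflavone | COc1cc(-c2oc3c(OC)c(O)cc(O)c3c(=O)c2OC)c(O)cc1O | target

Total step count: 11. Longest linear sequence: 8 steps (steps 1, 2, 3, 5, 8, 9, 10 and 11, counted from compound 1).

The three steps most likely to fail, riskiest first

Most at risk is step 10, the thermal ring expansion. The dienylketene may be consumed before it closes: by capture through the phenol that is forming, by oligomerisation, or after incomplete outward rotation of the methoxy group. The fallback for step 10 sets out from carbinol 15 and comes back to the route at 19; it inverts the order of ring expansion and O-methylation. Carbinol 15 is heated as such (PhMe, 110 °C, argon), the free 4-hydroxycyclobutenone being the parent substrate class of this rearrangement, with a hydroxyl that should turn outward at least as strongly as a methoxyl. Ring opening should give 6-[(1Z)-2-(benzyloxy)-1-hydroxy-4-oxobuta-1,3-dien-1-yl]-2-[2,4-bis(benzyloxy)-5-methoxyphenyl]-3-methoxy-4H-pyran-4-one F1 , six-electron closure onto pyranone C5 should give 7-(benzyloxy)-2-[2,4-bis(benzyloxy)-5-methoxyphenyl]-8-hydroxy-3-methoxy-4aH-chromene-4,5-dione F2 , and enolisation should give the hydroquinone 7-(benzyloxy)-2-[2,4-bis(benzyloxy)-5-methoxyphenyl]-5,8-dihydroxy-3-methoxy-4H-chromen-4-one F3 . Without exposure to air, F3 is treated with MeI (1 equiv) and K2CO3 in acetone. The C5 hydroxyl is held in the hydrogen bond to the C4 carbonyl, so only the C8 hydroxyl should be etherified, as in the partial methylation of 5,8-dihydroxyflavones, and 19 is reached.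

Second is step 8, the magnesiation and addition to the semisquarate. Deprotonation by the magnesium amide may be incomplete at the low temperature the pyranone tolerates, or may occur at C5 under direction by the carbonyl group and be followed by opening of the pyranone ring. The fallback for step 8 sets out from 9 and comes back to the route at 15; it separates C–H metalation from generation of the nucleophile. Compound 9 is zincated with TMPZnCl·LiCl (THF, 25 °C), the base whose preference for the position next to the ring oxygen of chromones is established, to give chloro{6-[2,4-bis(benzyloxy)-5-methoxyphenyl]-5-methoxy-4-oxo-4H-pyran-2-yl}zinc F4 , and iodolysis with I2 gives 2-[2,4-bis(benzyloxy)-5-methoxyphenyl]-6-iodo-3-methoxy-4H-pyran-4-one F5 . Iodine–magnesium exchange on F5 with iPrMgCl·LiCl (THF, −78 °C) then forms 14 position-specifically and without any amide base, and addition to 13 under the conditions of step 8 gives 15.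

Third is step 5, the zincation and Negishi coupling. Zincation may not be confined to C2, since C6–H is also next to the ring oxygen, or transmetalation of the electron-poor pyranonylzinc to palladium may be slow enough for homocoupling to take over. The fallback for step 5 sets out from 6 and 5 and comes back to the route at 9; it reverses the polarity of the coupling. Compound 6 is brominated with NBS (MeCN, 0 °C) ortho to its enolic hydroxyl, the position at which 3-hydroxypyran-4-ones react with electrophiles, to give 2-bromo-3-hydroxy-4H-pyran-4-one F6 , and MeI with K2CO3 in acetone gives 2-bromo-3-methoxy-4H-pyran-4-one F7 . Iodide 5 is converted by iodine–magnesium exchange (iPrMgCl·LiCl, THF, 0 → 25 °C) into [2,4-bis(benzyloxy)-5-methoxyphenyl]magnesium chloride F8 and then with ZnCl2 into [2,4-bis(benzyloxy)-5-methoxyphenyl]zinc chloride F9 . Negishi coupling of F9 with F7 (Pd(OAc)2, SPhos, THF, 50 °C) gives 9, the site of the new bond now being fixed by the halogen.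

Further compounds
F1 | step 10 | 6-[(1Z)-2-(benzyloxy)-1-hydroxy-4-oxobuta-1,3-dien-1-yl]-2-[2,4-bis(benzyloxy)-5-methoxyphenyl]-3-methoxy-4H-pyran-4-one | O=C=C/C(OCc1ccccc1)=C(/O)c1cc(=O)c(OC)c(-c2cc(OC)c(OCc3ccccc3)cc2OCc2ccccc2)o1
F2 | step 10 | 7-(benzyloxy)-2-[2,4-bis(benzyloxy)-5-methoxyphenyl]-8-hydroxy-3-methoxy-4aH-chromene-4,5-dione, racemic | O=C1C=C(OCc2ccccc2)C(O)=C2OC(c3cc(OC)c(OCc4ccccc4)cc3OCc3ccccc3)=C(OC)C(=O)C12
F3 | step 10 | 7-(benzyloxy)-2-[2,4-bis(benzyloxy)-5-methoxyphenyl]-5,8-dihydroxy-3-methoxy-4H-chromen-4-one | COc1cc(-c2oc3c(O)c(OCc4ccccc4)cc(O)c3c(=O)c2OC)c(OCc2ccccc2)cc1OCc1ccccc1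
F4 | step 8 | chloro{6-[2,4-bis(benzyloxy)-5-methoxyphenyl]-5-methoxy-4-oxo-4H-pyran-2-yl}zinc, LiCl complex | COc1c(-c2cc(OC)c(OCc3ccccc3)cc2OCc2ccccc2)oc([Zn]Cl)cc1=O
F5 | step 8 | 2-[2,4-bis(benzyloxy)-5-methoxyphenyl]-6-iodo-3-methoxy-4H-pyran-4-one | COc1c(-c2cc(OC)c(OCc3ccccc3)cc2OCc2ccccc2)oc(I)cc1=O
F6 | step 5 | 2-bromo-3-hydroxy-4H-pyran-4-one | O=c1ccoc(Br)c1O
F7 | step 5 | 2-bromo-3-methoxy-4H-pyran-4-one | COc1c(Br)occc1=O
F8 | step 5 | [2,4-bis(benzyloxy)-5-methoxyphenyl]magnesium chloride, LiCl complex | COc1cc([Mg]Cl)c(OCc2ccccc2)cc1OCc1ccccc1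
F9 | step 5 | [2,4-bis(benzyloxy)-5-methoxyphenyl]zinc chloride | COc1cc([Zn]Cl)c(OCc2ccccc2)cc1OCc1ccccc1
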